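**Plan**

1. Numbering (bisabolane): ring C1(OAc)–C2(OAng)–C3(Me,OH)–C4(Cl)–C5H2–C6; chain C7(=C14H2)–C8(OAng)–C9H2–C10/C11 epoxide; β = face of the C1/C2 oxygens.
2. Retrosynthesis: remove the C10–C11 epoxide oxygen and the three acyl groups, take C8–OH back to a ketone and C4–Cl/C3–OH back to the C3=C4 alkene, then cut C6–C7, then the C8–O(C1) ketal bond, then C8–C9.
3. Forward: lithiated methoxyallene and prenyl bromide give an allene holding C7, C8, C14 and C9–C13. NBS ketalisation hangs it by C8 on the C1 oxygen of toluene cis-dihydrodiol (ring bought intact, an enzymatic dearomatisation product). A vinyl-radical cyclisation then forms C6–C7 and a temporary cis-fused tetrahydrofuran (C1–O–C8–C7–C6).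
4. Enabling feature: C1–OH sits next to C6, the terminus of the C3=C4–C5=C6 diene, and C8 is a ketone-level carbon next to the sp2 carbon C7. A C1–O–C8 ketal therefore holds a C7 vinyl radical (2-bromoallyl unit, C7=C14H2 already in place) five atoms from C6, and the diene leaves C3=C4 behind for the chlorohydrin.
5. Stereochemistry: C1 and C2 come from the diol; C6 from C1 through the cis ring fusion; C3/C4 from C2–OH-directed epoxidation and anti opening by chloride; C8 from CBS reduction; C10 from Shi epoxidation; angelate geometry from angelic acid.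
6. Helper removal: ketal hydrolysis returns C1–OH and the C8 ketone. The ketal also masks C1–O and C8=O while C2 is acylated, so no protecting group is used.

Key step: step 3

Assumption: toluene cis-dihydrodiol 5 (microbial dihydroxylation product of toluene) and the L-fructose-derived enantiomer of the Shi ketone are taken as purchasable.

**Route**

Step 1
Reactants: 1 methoxyallene; 2 prenyl bromide
Product: 4 3-methoxy-6-methylhepta-1,2,5-triene, via 1-lithio-1-methoxyallene 3 (not isolated)
Conditions: n-BuLi, THF, −78 to −40 °C; then 2, −78 to 0 °C; aq. NaHCO3 work-up, used crude (acid-free glassware)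
Reagents that add atoms: none
Why: α-Lithiation of an alkoxyallene and SN2 alkylation at its C1 with a primary allylic bromide is standard alkoxyallene chemistry; no stereocentre is formed.

Step 2
Reactants: 4 3-methoxy-6-methylhepta-1,2,5-triene; 5 (1S,2R)-3-methylcyclohexa-3,5-diene-1,2-diol
Product: 6 (1S,2R)-1-O-(2-bromo-3-methoxy-6-methylhepta-1,5-dien-3-yl)-3-methylcyclohexa-3,5-diene-1,2-diol (C1 mixed methyl ketal, both epimers at the ketal carbon)
Conditions: NBS, 2,6-lutidine (cat.), THF–CH2Cl2, −78 to −30 °C
Reagents that add atoms: N-bromosuccinimide, O=C1CCC(=O)N1Br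
Why: NBS attacks the central allene carbon (C7) of the enol-ether π bond and the C8 oxocarbenium ion should be captured by the less hindered C1 hydroxyl (C2–OH is flanked by the C3 methyl), a haloalkoxylation of an alkoxyallene as used for Ueno–Stork bromoacetals; the ketal centre forms as an inconsequential epimer mixture.

Step 3
Reactants: 6 C1 mixed bromoketal
Product: 7 (3aR,7R,7aS)-2-methoxy-6-methyl-3-methylidene-2-(3-methylbut-2-en-1-yl)-2,3,3a,4,7,7a-hexahydro-1-benzofuran-7-ol (ketal epimers at C2; bisabolane: C6–C7 bond β, C2–OH free, C3=C4 retained)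
Conditions: Bu3SnH (slow addition), AIBN (cat.), PhH, 80 °C, high dilution
Reagents that add atoms: none
Why: Bu3Sn• abstracts bromine from the 2-bromoallyl unit to give the σ-vinyl radical at C7, which adds to C6, the terminus of the C3=C4–C5=C6 diene held five atoms away by the C1–O–C8 ketal, and the resulting C3–C4–C5 allyl radical takes hydrogen from the stannane. The closest known reaction type is the Ueno–Stork haloacetal radical cyclisation in its 2-bromoallyl (vinyl radical) variant, which gives 3-methylene-2-alkoxytetrahydrofurans. The ring closed is the temporary tetrahydrofuran C1–O–C8–C7–C6, in the 5-exo-trig mode. The only new stereocentre, C6, is fixed by the C1 stereocentre of the diol, because the five-membered ring can only be cis-fused to the cyclohexene, so C7 arrives on the face of the C1 oxygen. The step needs attack at C6 and not C5 (5-exo over 6-endo, reinforced by allyl-radical formation), no closure onto the prenyl alkene (only 4-exo or 5-endo available), and hydrogen return at the secondary C5 and not the methyl-bearing C3 so that the trisubstituted C3=C4 alkene survives; dilution and slow stannane addition suppress reduction of the vinyl radical before closure.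

Step 4
Reactants: 7 bicyclic ketal
Product: 8 3β,4β-epoxide of 7 (5,6-epoxide of the hexahydrobenzofuran, cis to the C2 hydroxyl)
Conditions: VO(acac)2 (cat.), t-BuOOH (decane), CH2Cl2, 0 °C to rt
Reagents that add atoms: tert-butyl hydroperoxide, CC(C)(C)OO
Why: Vanadium-catalysed hydroxyl-directed epoxidation of an allylic alcohol: the peroxide bound to the C2 alkoxide delivers oxygen to C3=C4 on the C2–OH face, setting C3, while the prenyl and exocyclic alkenes, which have no allylic hydroxyl, should not react.

Step 5
Reactants: 8 epoxy alcohol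
Product: 9 (1S,2S,3S,4S,6R) chlorohydrin ketal (4α-Cl, 3β-OH, 2β-OH; C1–O and C8 still in the methyl ketal)
Conditions: Li2CuCl4, THF, rt; H2O work-up
Reagents that add atoms: dilithium tetrachlorocuprate, [Li+].[Li+].Cl[Cu-2](Cl)(Cl)Cl
Why: Soft chloride opens the trisubstituted epoxide by SN2 attack at the secondary C4, anti to oxygen and trans-diaxial (Fürst–Plattner), giving 4α-Cl and the tertiary 3β-OH; the neutral medium should spare the ketal and avoid opening at the tertiary carbon.

Step 6
Reactants: 9 chlorohydrin ketal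
Product: 10 2-O-angelate of 9
Conditions: angelic acid, 2,4,6-trichlorobenzoyl chloride, Et3N (excess), PhMe, rt; then 9, 75 °C (no DMAP)
Reagents that add atoms: angelic acid, C/C=C(/C)C(=O)O
Why: Yamaguchi-type mixed-anhydride esterification without DMAP, conditions chosen to avoid angelate-to-tiglate isomerisation; C2–OH is the only acylable hydroxyl (C1–O is in the ketal, C3–OH is tertiary).

Step 7
Reactants: 10 angelate ketal
Product: 11 (1S,2S,3S,4S,6R)-2-angeloyloxy-4-chloro-1,3-dihydroxybisabola-7(14),10-dien-8-one
Conditions: PPTS (cat.), acetone–H2O, rt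
Reagents that add atoms: water, O
Why: Mild acid hydrolysis of the mixed ketal, whose oxocarbenium ion is stabilised by the adjacent methylidene group, releases the C8 ketone (α-methylene enone) and C1–OH and so removes the tether; re-closure by oxa-Michael addition would be a disfavoured 5-endo-trig process.

Step 8
Reactants: 11 hydroxy enone
Product: 12 1-O-acetate of 11
Conditions: Ac2O, pyridine, DMAP (cat.), CH2Cl2, 0 °C to rt
Reagents that add atoms: acetic anhydride, CC(=O)OC(C)=O
Why: DMAP-catalysed acetylation of the single secondary hydroxyl (C1); the tertiary C3–OH should not be acylated under these conditions.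

Step 9
Reactants: 12 acetoxy enone
Product: 13 (8S)-allylic alcohol of 12
Conditions: (R)-Me-CBS oxazaborolidine, catecholborane, PhMe, −78 °C; aqueous work-up
Reagents that add atoms: none
Why: Corey–Bakshi–Shibata reduction: with the α-branched alkenyl group (C7) as the large and CH2-prenyl as the small substituent, the (R)-catalyst should give the (8S)-alcohol; catecholborane at −78 °C gives 1,2-reduction without hydroboration of the alkenes.

Step 10
Reactants: 13 (8S)-alcohol
Product: 14 (1S,2S,3S,4S,6R,8S)-1-acetoxy-2,8-bis(angeloyloxy)-4-chloro-3-hydroxybisabola-7(14),10-diene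
Conditions: angelic acid, 2,4,6-trichlorobenzoyl chloride, Et3N (excess), PhMe, rt; then 13, 60 °C (no DMAP)
Reagents that add atoms: angelic acid, C/C=C(/C)C(=O)O
Why: Same DMAP-free Yamaguchi-type esterification as step 6, now on the only remaining secondary hydroxyl (C8); C8 is not touched, so its configuration is kept.

Step 11
Reactants: 14 bis-angelate diene
Product: 15 target, (1S,2S,3S,4S,6R,8S,10S)-1-acetoxy-2,8-bis(angeloyloxy)-4-chloro-10,11-epoxy-3-hydroxybisabol-7(14)-ene
Conditions: L-fructose-derived (ent) Shi ketone (portions), Oxone, NaHCO3 (pH about 8), aq. Na2EDTA, MeCN–DMM, 0 °C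
Reagents that add atoms: potassium peroxymonosulfate (Oxone), [K+].[O-]S(=O)(=O)OO
Why: Shi epoxidation: the chiral dioxirane should react with the electron-rich trisubstituted C10=C11 alkene in preference to the 1,1-disubstituted C7=C14 and the electron-poor angelate alkenes, and the ent-ketone gives the (10S)-epoxide by reagent control; the near-neutral pH is chosen to spare the chlorohydrin and the esters.

**Compound list**

1 | methoxyallene (1-methoxypropa-1,2-diene) | COC=C=C | starting material
2 | prenyl bromide (1-bromo-3-methylbut-2-ene) | CC(C)=CCBr | starting material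
3 | 1-lithio-1-methoxyallene | [Li]C(OC)=C=C | intermediate
4 | 3-methoxy-6-methylhepta-1,2,5-triene | C=C=C(OC)CC=C(C)C | intermediate
5 | (1S,2R)-3-methylcyclohexa-3,5-diene-1,2-diol (toluene cis-dihydrodiol) | C1=CC=C(C)[C@@H](O)[C@H]1O | starting material
6 | (1S,2R)-1-O-(2-bromo-3-methoxy-6-methylhepta-1,5-dien-3-yl)-3-methylcyclohexa-3,5-diene-1,2-diol (ketal epimers) | C1=CC=C(C)[C@@H](O)[C@H]1OC(OC)(CC=C(C)C)C(Br)=C | intermediate
7 | (3aR,7R,7aS)-2-methoxy-6-methyl-3-methylidene-2-(3-methylbut-2-en-1-yl)-2,3,3a,4,7,7a-hexahydro-1-benzofuran-7-ol (ketal epimers) | C=C1[C@H]2CC=C(C)[C@@H](O)[C@H]2OC1(OC)CC=C(C)C | intermediate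
8 | 3β,4β-epoxide of 7 (epoxide cis to the C2 hydroxyl) | C=C1[C@H]2C[C@H]3O[C@@]3(C)[C@@H](O)[C@H]2OC1(OC)CC=C(C)C | intermediate
9 | (1S,2S,3S,4S,6R) chlorohydrin ketal (4α-Cl, 2β,3β-diol, C1–O–C8 methyl ketal) | C=C1[C@H]2C[C@H](Cl)[C@@](C)(O)[C@@H](O)[C@H]2OC1(OC)CC=C(C)C | intermediate
10 | 2-O-angelate of 9 | C=C1[C@H]2C[C@H](Cl)[C@@](C)(O)[C@@H](OC(=O)/C(C)=C\C)[C@H]2OC1(OC)CC=C(C)C | intermediate
11 | (1S,2S,3S,4S,6R)-2-angeloyloxy-4-chloro-1,3-dihydroxybisabola-7(14),10-dien-8-one | C=C(C(=O)CC=C(C)C)[C@H]1C[C@H](Cl)[C@@](C)(O)[C@@H](OC(=O)/C(C)=C\C)[C@H]1O | intermediate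
12 | (1S,2S,3S,4S,6R)-1-acetoxy-2-angeloyloxy-4-chloro-3-hydroxybisabola-7(14),10-dien-8-one | C=C(C(=O)CC=C(C)C)[C@H]1C[C@H](Cl)[C@@](C)(O)[C@@H](OC(=O)/C(C)=C\C)[C@H]1OC(C)=O | intermediate
13 | (1S,2S,3S,4S,6R,8S)-1-acetoxy-2-angeloyloxy-4-chloro-3,8-dihydroxybisabola-7(14),10-diene | C=C([C@H](CC=C(C)C)O)[C@H]1C[C@H](Cl)[C@@](C)(O)[C@@H](OC(=O)/C(C)=C\C)[C@H]1OC(C)=O | intermediate
14 | (1S,2S,3S,4S,6R,8S)-1-acetoxy-2,8-bis(angeloyloxy)-4-chloro-3-hydroxybisabola-7(14),10-diene | C=C([C@H](CC=C(C)C)OC(=O)/C(C)=C\C)[C@H]1C[C@H](Cl)[C@@](C)(O)[C@@H](OC(=O)/C(C)=C\C)[C@H]1OC(C)=O | intermediate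
15 | (1S,2S,3S,4S,6R,8S,10S)-1-acetoxy-2,8-bis(angeloyloxy)-4-chloro-10,11-epoxy-3-hydroxybisabol-7(14)-ene (CNP0313121.1) | C=C([C@H](C[C@@H]1OC1(C)C)OC(=O)/C(C)=C\C)[C@H]1C[C@H](Cl)[C@@](C)(O)[C@@H](OC(=O)/C(C)=C\C)[C@H]1OC(C)=O | target

**Step count and risks**

Total steps: 11. Longest linear sequence: 11 (methoxyallene to target; the diol enters at step 2).

Steps most likely to fail:

1. Step 2. What may go wrong: ketalisation at the C2 hydroxyl or at both hydroxyls (poor regioselectivity), or acid-triggered dehydration of the dienediol to a cresol. The fallback differentiates the hydroxyls with protecting groups instead of relying on substrate selectivity; it sets out from 5 and returns at 7. Silylation of the less hindered C1–OH (TBSCl, imidazole, DMF, −20 °C) should give the 1-O-TBS ether F1. Acetylation (Ac2O, pyridine, DMAP) should give the 2-O-acetyl-1-O-TBS derivative F2. Buffered desilylation (HF·pyridine, pyridine–THF, 0 °C) should give the 2-O-acetate F3, with only C1–OH free. Bromoketalisation with 4 and NBS as in step 2 should give the bromoketal acetate F4, and cyclisation as in step 3 the bicyclic ketal acetate F5. Methanolysis (K2CO3, MeOH, 0 °C) then gives 7.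

2. Step 3. What may go wrong: hydrogen transfer to the vinyl radical before ring closure, or hydrogen return to the allyl radical at C3, which would move the ring alkene to C4=C5. The fallback makes the bond by an organopalladium pathway instead of a free radical; it sets out from 6 and returns at 7 directly. With Pd(PPh3)4 (cat.) and slowly added Bu3SnH in THF at 50 °C, oxidative addition into C7–Br should be followed by 5-exo syn-carbopalladation of C5=C6 on the tethered face (reductive Heck type) and reduction of the η3-allylpalladium at its less hindered C5 terminus. No new compound arises (F0).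

3. Step 11. What may go wrong: base-promoted reclosure of the chlorohydrin to the 3,4-epoxide, ester hydrolysis or acyl migration in the aqueous buffer, or incomplete facial selectivity. The fallback epoxidises before any base-sensitive group exists; it sets out from 8 and returns at 15. Shi epoxidation of 8 under the standard basic protocol (ent-Shi ketone, Oxone, K2CO3, pH 10.5, 0 °C) should give the diepoxide F6; there the prenyl alkene is the only electron-rich alkene and no ester or chlorohydrin is present. Hydroxyl-directed chloride opening of the 2,3-epoxy alcohol alone (Ti(OiPr)4, Et2NH·HCl, CH2Cl2) should give the chlorohydrin epoxide F7. Angeloylation as in step 6 should give the angelate F8. Ketal hydrolysis with PPTS in wet acetone at 0 °C should give the hydroxy enone epoxide F9, the step where the side-chain epoxide is at risk from acid. Acetylation as in step 8 should give the acetate F10 and CBS reduction as in step 9 the (8S)-alcohol F11. Angeloylation as in step 10 then gives 15.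

**Further compounds**

F1 | step 2 | (1S,2R)-1-O-(tert-butyldimethylsilyl)-3-methylcyclohexa-3,5-diene-1,2-diol | C1=CC=C(C)[C@@H](O)[C@H]1O[Si](C)(C)C(C)(C)C
F2 | step 2 | 2-O-acetyl-1-O-TBS derivative of 5 | C1=CC=C(C)[C@@H](OC(C)=O)[C@H]1O[Si](C)(C)C(C)(C)C
F3 | step 2 | 2-O-acetate of 5 | C1=CC=C(C)[C@@H](OC(C)=O)[C@H]1O
F4 | step 2 | 2-O-acetate of bromoketal 6 | C1=CC=C(C)[C@@H](OC(C)=O)[C@H]1OC(OC)(CC=C(C)C)C(Br)=C
F5 | step 2 | 2-O-acetate of bicyclic ketal 7 | C=C1[C@H]2CC=C(C)[C@@H](OC(C)=O)[C@H]2OC1(OC)CC=C(C)C
F0 | step 3 | none | none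
F6 | step 11 | (10S)-10,11-epoxide of 8 (diepoxide) | C=C1[C@H]2C[C@H]3O[C@@]3(C)[C@@H](O)[C@H]2OC1(OC)C[C@@H]4OC4(C)C
F7 | step 11 | (10S)-10,11-epoxide of 9 | C=C1[C@H]2C[C@H](Cl)[C@@](C)(O)[C@@H](O)[C@H]2OC1(OC)C[C@@H]3OC3(C)C
F8 | step 11 | (10S)-10,11-epoxide of 10 | C=C1[C@H]2C[C@H](Cl)[C@@](C)(O)[C@@H](OC(=O)/C(C)=C\C)[C@H]2OC1(OC)C[C@@H]3OC3(C)C
F9 | step 11 | (10S)-10,11-epoxide of 11 | C=C(C(=O)C[C@@H]1OC1(C)C)[C@H]2C[C@H](Cl)[C@@](C)(O)[C@@H](OC(=O)/C(C)=C\C)[C@H]2O
F10 | step 11 | (10S)-10,11-epoxide of 12 | C=C(C(=O)C[C@@H]1OC1(C)C)[C@H]2C[C@H](Cl)[C@@](C)(O)[C@@H](OC(=O)/C(C)=C\C)[C@H]2OC(C)=O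
F11 | step 11 | (10S)-10,11-epoxide of 13 | C=C([C@H](C[C@@H]1OC1(C)C)O)[C@H]2C[C@H](Cl)[C@@](C)(O)[C@@H](OC(=O)/C(C)=C\C)[C@H]2OC(C)=O
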